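**Retrosynthetic overview**
- The seven phenols are unmasked last (MOM ethers). The aryl ketone C(O)–aryl bond is cut to a cyclohexenecarbonyl chloride and a prenylated resorcinol arylzinc (Pd-catalysed acylation), and the chalcone enone to an aryl methyl ketone plus 2,4-bis(MOM-oxy)benzaldehyde (Claisen–Schmidt).
- Key disconnection: the ring C2–aryl bond, made by a stereoinvertive Pd-catalysed allyl–aryl coupling of an all-trans cyclohexenyl carbonate with a 3-acetyl-2,6-bis(MOM-oxy)phenylzinc iodide. This sets the cis C1/C2 relationship.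
- The cyclohexene is the only ring built and is formed first: Heck reaction to an aryl enone, asymmetric Michael/aldol annulation with methyl acetoacetate, then Luche reduction to the all-trans allylic alcohol.
- Four branches (core, acetyl-aryl iodide, benzaldehyde, prenyl arene) from 4-iodophenol, resorcinol, methyl vinyl ketone, methyl acetoacetate, acetic acid and prenyl bromide converge in three late couplings.
- Target read from the SMILES as the (1R,2S,6S) cyclohex-3-ene: aroyl (C1) cis to the chalcone aryl (C2) and trans to the 4-hydroxyphenyl (C6).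

Assumption: the sense of induction of the cinchona primary amine in step 3 is taken by analogy; if the (6R) antipode forms, the pseudoenantiomeric 9-amino-9-deoxy-epi-quinine is used instead.

**Route**

Step 1
Reactants: 1 4-iodophenol
Product: 2 1-iodo-4-(methoxymethoxy)benzene
Conditions: MOMCl, i-Pr2NEt, CH2Cl2, 0 °C to rt
Reagents that add atoms: chloromethyl methyl ether, COCCl
Why: Phenoxide O-alkylation (MOM ether formation) masks the phenol for the later organometallic and basic steps.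

Step 2
Reactants: 2 1-iodo-4-(methoxymethoxy)benzene; 3 but-3-en-2-one
Product: 4 (3E)-4-[4-(methoxymethoxy)phenyl]but-3-en-2-one
Conditions: Pd(OAc)2 (2 mol %), P(o-tol)3 (4 mol %), Et3N, MeCN, 80 °C
Reagents that add atoms: none
Why: Mizoroki–Heck reaction: oxidative addition of the aryl iodide, syn insertion into the enone and syn β-hydride elimination give the E-configured aryl enone.

Step 3
Reactants: 4 (3E)-4-[4-(methoxymethoxy)phenyl]but-3-en-2-one; 5 methyl 3-oxobutanoate
Product: 7 methyl (1R,6S)-6-[4-(methoxymethoxy)phenyl]-4-methyl-2-oxocyclohex-3-ene-1-carboxylate, via Michael adduct 6 (not isolated)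
Conditions: 9-amino-9-deoxy-epi-quinidine (20 mol %), PhCO2H (40 mol %), toluene, 40 °C then 60 °C
Reagents that add atoms: none
Why: Asymmetric Robinson-type annulation (iminium-activated Michael addition then intramolecular aldol condensation): the cinchona primary amine shields one face of the enone iminium so that C6 is set as (S), and the doubly activated C1 equilibrates to the trans (1R) β-keto ester.

Step 4
Reactants: 7 methyl (1R,6S)-6-[4-(methoxymethoxy)phenyl]-4-methyl-2-oxocyclohex-3-ene-1-carboxylate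
Product: 8 methyl (1R,2R,6S)-2-hydroxy-6-[4-(methoxymethoxy)phenyl]-4-methylcyclohex-3-ene-1-carboxylate
Conditions: NaBH4, CeCl3·7H2O, MeOH, −78 to −40 °C
Reagents that add atoms: none
Why: Luche reduction: 1,2-selective hydride delivery by axial attack next to the equatorial ester gives the equatorial (2R) alcohol, trans to the ester and cis to the aryl group (substrate control).

Step 5
Reactants: 8 methyl (1R,2R,6S)-2-hydroxy-6-[4-(methoxymethoxy)phenyl]-4-methylcyclohex-3-ene-1-carboxylate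
Product: 9 methyl (1R,2R,6S)-2-[(methoxycarbonyl)oxy]-6-[4-(methoxymethoxy)phenyl]-4-methylcyclohex-3-ene-1-carboxylate
Conditions: ClCO2Me, pyridine, CH2Cl2, 0 °C
Reagents that add atoms: methyl chloroformate, COC(=O)Cl
Why: O-acylation with a chloroformate under a weak base at 0 °C gives the allylic carbonate without β-elimination of the aldol-type ester.

Step 6
Reactants: 10 resorcinol; 11 acetic acid
Product: 12 1-(2,4-dihydroxyphenyl)ethanone
Conditions: ZnCl2, AcOH (neat), 140 °C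
Reagents that add atoms: none
Why: Nencki reaction (ZnCl2-promoted Friedel–Crafts C-acylation by acetic acid) takes place para to one hydroxyl and ortho to the other of resorcinol.

Step 7
Reactants: 12 1-(2,4-dihydroxyphenyl)ethanone
Product: 13 1-(2,4-dihydroxy-3-iodophenyl)ethanone
Conditions: I2, HIO3, EtOH/H2O, rt
Reagents that add atoms: iodine, II; iodic acid, O[I](=O)=O
Why: Electrophilic aromatic iodination at the position flanked by both hydroxyl groups, the most activated one of the chelated ketone, with HIO3 reoxidising iodide so that all iodine is used.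

Step 8
Reactants: 13 1-(2,4-dihydroxy-3-iodophenyl)ethanone
Product: 14 1-[3-iodo-2,4-bis(methoxymethoxy)phenyl]ethanone
Conditions: NaH, MOMCl, DMF, 0 °C to rt
Reagents that add atoms: chloromethyl methyl ether, COCCl
Why: Double phenoxide O-alkylation (MOM ether formation), with NaH needed for the hydrogen-bonded, flanked 2-OH.

Step 9
Reactants: 10 resorcinol
Product: 16 2,4-dihydroxybenzaldehyde, via iminium chloride 15 (not isolated)
Conditions: (COCl)2, DMF, MeCN, −15 °C to rt; then H2O, 50 °C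
Reagents that add atoms: N,N-dimethylformamide, CN(C)C=O; water, O
Why: Vilsmeier–Haack formylation para to one hydroxyl of resorcinol, then hydrolysis of the iminium salt to the aldehyde.

Step 10
Reactants: 16 2,4-dihydroxybenzaldehyde
Product: 17 2,4-bis(methoxymethoxy)benzaldehyde
Conditions: NaH, MOMCl, DMF, 0 °C to rt
Reagents that add atoms: chloromethyl methyl ether, COCCl
Why: Double phenoxide O-alkylation (MOM ether formation) of a non-enolisable aldehyde.

Step 11
Reactants: 10 resorcinol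
Product: 18 1,3-bis(methoxymethoxy)benzene
Conditions: NaH, MOMCl, DMF, 0 °C to rt
Reagents that add atoms: chloromethyl methyl ether, COCCl
Why: Double phenoxide O-alkylation (MOM ether formation) installs the two directing groups for ortho-metalation.

Step 12
Reactants: 18 1,3-bis(methoxymethoxy)benzene; 19 1-bromo-3-methylbut-2-ene
Product: 21 1,3-bis(methoxymethoxy)-2-(3-methylbut-2-en-1-yl)benzene, via aryllithium 20 (not isolated)
Conditions: n-BuLi, THF, 0 °C; then CuI (10 mol %), 19, −78 °C to rt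
Reagents that add atoms: none
Why: Directed ortho-metalation at C2 between the two MOM ethers, then copper-catalysed SN2 allylation with prenyl bromide gives the linear prenyl arene.

Step 13
Reactants: 9 methyl (1R,2R,6S)-2-[(methoxycarbonyl)oxy]-6-[4-(methoxymethoxy)phenyl]-4-methylcyclohex-3-ene-1-carboxylate; 14 1-[3-iodo-2,4-bis(methoxymethoxy)phenyl]ethanone
Product: 23 methyl (1R,2S,6S)-2-[3-acetyl-2,6-bis(methoxymethoxy)phenyl]-6-[4-(methoxymethoxy)phenyl]-4-methylcyclohex-3-ene-1-carboxylate, via arylzinc iodide 22 (not isolated)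
Conditions: 14, Zn dust, LiCl, THF, 25 °C; then 9, Pd2(dba)3·CHCl3 (2.5 mol %), P(2-furyl)3 (10 mol %), dimethyl fumarate (20 mol %), THF, 25 to 40 °C
Reagents that add atoms: none
Why: Proposed new method: a stereoinvertive Negishi-type allyl–aryl coupling on a substrate class where it has not been shown (an ester-flanked, trisubstituted cyclohexenyl carbonate with a di-ortho-alkoxy, ketone-bearing arylzinc); zerovalent palladium ionises the carbonate anti, so the metal sits on the face of the C1 ester (where C1–H is anti to it and cannot β-eliminate), the arylzinc transmetalates, and inner-sphere reductive elimination, sped up by the π-acidic furylphosphine and fumarate, delivers the aryl from the palladium face to the less substituted allyl terminus C2, which sets C2 as (S), cis to the ester and trans to the C6 aryl, by net inversion; the closest known reaction type is the palladium-catalysed allylic arylation of cyclohexenyl esters with arylzinc halides, which runs with inversion.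

Step 14
Reactants: 23 methyl (1R,2S,6S)-2-[3-acetyl-2,6-bis(methoxymethoxy)phenyl]-6-[4-(methoxymethoxy)phenyl]-4-methylcyclohex-3-ene-1-carboxylate
Product: 24 (1R,2S,6S)-2-[3-acetyl-2,6-bis(methoxymethoxy)phenyl]-6-[4-(methoxymethoxy)phenyl]-4-methylcyclohex-3-ene-1-carboxylic acid
Conditions: Me3SnOH, ClCH2CH2Cl, 80 °C; then 0.1 M aq. HCl wash, 0 °C
Reagents that add atoms: trimethyltin hydroxide, C[Sn](C)(C)O
Why: Trimethyltin hydroxide ester cleavage (mild nucleophilic hydrolysis through a tin carboxylate) avoids enolisation, so C1 keeps its configuration.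

Step 15
Reactants: 24 (1R,2S,6S)-2-[3-acetyl-2,6-bis(methoxymethoxy)phenyl]-6-[4-(methoxymethoxy)phenyl]-4-methylcyclohex-3-ene-1-carboxylic acid; 17 2,4-bis(methoxymethoxy)benzaldehyde
Product: 25 (1R,2S,6S)-2-{3-[(2E)-3-[2,4-bis(methoxymethoxy)phenyl]prop-2-enoyl]-2,6-bis(methoxymethoxy)phenyl}-6-[4-(methoxymethoxy)phenyl]-4-methylcyclohex-3-ene-1-carboxylic acid
Conditions: KOH (aq.), EtOH, rt; then AcOH to pH 5
Reagents that add atoms: none
Why: Claisen–Schmidt condensation (crossed aldol, E1cB dehydration) gives the E-chalcone, while the carboxylate at C1 cannot enolise under these conditions.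

Step 16
Reactants: 25 (1R,2S,6S)-2-{3-[(2E)-3-[2,4-bis(methoxymethoxy)phenyl]prop-2-enoyl]-2,6-bis(methoxymethoxy)phenyl}-6-[4-(methoxymethoxy)phenyl]-4-methylcyclohex-3-ene-1-carboxylic acid; 21 1,3-bis(methoxymethoxy)-2-(3-methylbut-2-en-1-yl)benzene
Product: 29 [(1R,2S,6S)-2-{3-[(2E)-3-[2,4-bis(methoxymethoxy)phenyl]prop-2-enoyl]-2,6-bis(methoxymethoxy)phenyl}-6-[4-(methoxymethoxy)phenyl]-4-methylcyclohex-3-en-1-yl][2,4-bis(methoxymethoxy)-3-(3-methylbut-2-en-1-yl)phenyl]methanone, via acid chloride 26 (not isolated), via aryllithium 27 (not isolated), via arylzinc chloride 28 (not isolated)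
Conditions: 21, n-BuLi, TMEDA, THF, 0 °C, then ZnCl2; 25, 1-chloro-N,N,2-trimethylprop-1-en-1-amine, CH2Cl2, 0 °C; combine, Pd(PPh3)4 (5 mol %), THF, 0 °C to rt
Reagents that add atoms: none
Why: Negishi acylation: neutral acid chloride formation (Ghosez reagent), ortho-lithiation of the prenyl arene next to a MOM ether, transmetalation to zinc and palladium-catalysed acyl–aryl coupling form the ketone without base, so C1 is not epimerised and the enone is not attacked.

Step 17
Reactants: 29 hepta-MOM ether of the target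
Product: 30 [(1R,2S,6S)-2-{2,6-dihydroxy-3-[(2E)-3-(2,4-dihydroxyphenyl)prop-2-enoyl]phenyl}-6-(4-hydroxyphenyl)-4-methylcyclohex-3-en-1-yl][2,4-dihydroxy-3-(3-methylbut-2-en-1-yl)phenyl]methanone
Conditions: 3 M aq. HCl, MeOH, rt to 40 °C
Reagents that add atoms: none
Why: Acid-catalysed acetal exchange removes the seven MOM ethers under conditions mild enough for the prenyl group, the chalcone and the C1 stereocentre.

**Compound list**

1 | 4-iodophenol | Oc1ccc(I)cc1 | starting material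
2 | 1-iodo-4-(methoxymethoxy)benzene | COCOc1ccc(I)cc1 | intermediate
3 | but-3-en-2-one (methyl vinyl ketone) | CC(=O)C=C | starting material
4 | (3E)-4-[4-(methoxymethoxy)phenyl]but-3-en-2-one | CC(=O)/C=C/c1ccc(OCOC)cc1 | intermediate
5 | methyl 3-oxobutanoate | COC(=O)CC(C)=O | starting material
6 | methyl (3S)-2-acetyl-3-[4-(methoxymethoxy)phenyl]-5-oxohexanoate (Michael adduct, both C2 epimers) | CC(=O)C[C@@H](C(C(C)=O)C(=O)OC)c1ccc(OCOC)cc1 | intermediate
7 | methyl (1R,6S)-6-[4-(methoxymethoxy)phenyl]-4-methyl-2-oxocyclohex-3-ene-1-carboxylate | COC(=O)[C@H]1C(=O)C=C(C)C[C@@H]1c1ccc(OCOC)cc1 | intermediate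
8 | methyl (1R,2R,6S)-2-hydroxy-6-[4-(methoxymethoxy)phenyl]-4-methylcyclohex-3-ene-1-carboxylate | COC(=O)[C@H]1[C@H](O)C=C(C)C[C@@H]1c1ccc(OCOC)cc1 | intermediate
9 | methyl (1R,2R,6S)-2-[(methoxycarbonyl)oxy]-6-[4-(methoxymethoxy)phenyl]-4-methylcyclohex-3-ene-1-carboxylate | COC(=O)[C@H]1[C@H](OC(=O)OC)C=C(C)C[C@@H]1c1ccc(OCOC)cc1 | intermediate
10 | resorcinol (benzene-1,3-diol) | Oc1cccc(O)c1 | starting material
11 | acetic acid | CC(=O)O | starting material
12 | 1-(2,4-dihydroxyphenyl)ethanone | CC(=O)c1ccc(O)cc1O | intermediate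
13 | 1-(2,4-dihydroxy-3-iodophenyl)ethanone | CC(=O)c1ccc(O)c(I)c1O | intermediate
14 | 1-[3-iodo-2,4-bis(methoxymethoxy)phenyl]ethanone | CC(=O)c1ccc(OCOC)c(I)c1OCOC | intermediate
15 | (2,4-dihydroxybenzylidene)dimethyliminium chloride | C[N+](C)=Cc1ccc(O)cc1O.[Cl-] | intermediate
16 | 2,4-dihydroxybenzaldehyde | O=Cc1ccc(O)cc1O | intermediate
17 | 2,4-bis(methoxymethoxy)benzaldehyde | COCOc1ccc(C=O)c(OCOC)c1 | intermediate
18 | 1,3-bis(methoxymethoxy)benzene | COCOc1cccc(OCOC)c1 | intermediate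
19 | 1-bromo-3-methylbut-2-ene (prenyl bromide) | CC(C)=CCBr | starting material
20 | [2,6-bis(methoxymethoxy)phenyl]lithium | [Li]c1c(OCOC)cccc1OCOC | intermediate
21 | 1,3-bis(methoxymethoxy)-2-(3-methylbut-2-en-1-yl)benzene | COCOc1cccc(OCOC)c1CC=C(C)C | intermediate
22 | [3-acetyl-2,6-bis(methoxymethoxy)phenyl]zinc iodide | CC(=O)c1ccc(OCOC)c([Zn]I)c1OCOC | intermediate
23 | methyl (1R,2S,6S)-2-[3-acetyl-2,6-bis(methoxymethoxy)phenyl]-6-[4-(methoxymethoxy)phenyl]-4-methylcyclohex-3-ene-1-carboxylate | COC(=O)[C@H]1[C@@H](c2c(OCOC)ccc(C(C)=O)c2OCOC)C=C(C)C[C@@H]1c1ccc(OCOC)cc1 | intermediate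
24 | (1R,2S,6S)-2-[3-acetyl-2,6-bis(methoxymethoxy)phenyl]-6-[4-(methoxymethoxy)phenyl]-4-methylcyclohex-3-ene-1-carboxylic acid | OC(=O)[C@H]1[C@@H](c2c(OCOC)ccc(C(C)=O)c2OCOC)C=C(C)C[C@@H]1c1ccc(OCOC)cc1 | intermediate
25 | (1R,2S,6S)-2-{3-[(2E)-3-[2,4-bis(methoxymethoxy)phenyl]prop-2-enoyl]-2,6-bis(methoxymethoxy)phenyl}-6-[4-(methoxymethoxy)phenyl]-4-methylcyclohex-3-ene-1-carboxylic acid | OC(=O)[C@H]1[C@@H](c2c(OCOC)ccc(C(=O)/C=C/c3ccc(OCOC)cc3OCOC)c2OCOC)C=C(C)C[C@@H]1c1ccc(OCOC)cc1 | intermediate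
26 | (1R,2S,6S)-2-{3-[(2E)-3-[2,4-bis(methoxymethoxy)phenyl]prop-2-enoyl]-2,6-bis(methoxymethoxy)phenyl}-6-[4-(methoxymethoxy)phenyl]-4-methylcyclohex-3-ene-1-carbonyl chloride | ClC(=O)[C@H]1[C@@H](c2c(OCOC)ccc(C(=O)/C=C/c3ccc(OCOC)cc3OCOC)c2OCOC)C=C(C)C[C@@H]1c1ccc(OCOC)cc1 | intermediate
27 | [2,4-bis(methoxymethoxy)-3-(3-methylbut-2-en-1-yl)phenyl]lithium | [Li]c1ccc(OCOC)c(CC=C(C)C)c1OCOC | intermediate
28 | chloro[2,4-bis(methoxymethoxy)-3-(3-methylbut-2-en-1-yl)phenyl]zinc | Cl[Zn]c1ccc(OCOC)c(CC=C(C)C)c1OCOC | intermediate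
29 | [(1R,2S,6S)-2-{3-[(2E)-3-[2,4-bis(methoxymethoxy)phenyl]prop-2-enoyl]-2,6-bis(methoxymethoxy)phenyl}-6-[4-(methoxymethoxy)phenyl]-4-methylcyclohex-3-en-1-yl][2,4-bis(methoxymethoxy)-3-(3-methylbut-2-en-1-yl)phenyl]methanone | CC(C)=CCc1c(OCOC)ccc(C(=O)[C@H]2[C@@H](c3c(OCOC)ccc(C(=O)/C=C/c4ccc(OCOC)cc4OCOC)c3OCOC)C=C(C)C[C@@H]2c2ccc(OCOC)cc2)c1OCOC | intermediate
30 | [(1R,2S,6S)-2-{2,6-dihydroxy-3-[(2E)-3-(2,4-dihydroxyphenyl)prop-2-enoyl]phenyl}-6-(4-hydroxyphenyl)-4-methylcyclohex-3-en-1-yl][2,4-dihydroxy-3-(3-methylbut-2-en-1-yl)phenyl]methanone | CC(C)=CCc1c(O)ccc(C(=O)[C@H]2[C@@H](c3c(O)ccc(C(=O)/C=C/c4ccc(O)cc4O)c3O)C=C(C)C[C@@H]2c2ccc(O)cc2)c1O | target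

**Step count and risks**

Total step count: 17. Longest linear sequence: 10 steps (1, 2, 3, 4, 5, 13, 14, 15, 16, 17); the three other branches are steps 6–8, 9–10 and 11–12.

Most likely to fail, step 13 (the new allyl–aryl coupling). Ionisation needs the carbonate pseudo-axial, which forces the all-trans ring into its triaxial half-chair. The β-carbonate ester can eliminate to a dienoate. The aryl group to be transferred is di-ortho-substituted. The fallback uses known chemistry, sets out from 14, 17, 13 and 2, and comes back to the route at 30.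
- Diene: Claisen–Schmidt condensation of 14 with 17 (KOH, EtOH) gives (2E)-3-[2,4-bis(methoxymethoxy)phenyl]-1-[3-iodo-2,4-bis(methoxymethoxy)phenyl]prop-2-en-1-one F1. Hydroboration of 2-methylbut-1-en-3-yne with pinacolborane (Cp2ZrHCl cat.) gives 4,4,5,5-tetramethyl-2-[(1E)-3-methylbuta-1,3-dien-1-yl]-1,3,2-dioxaborolane F2. Suzuki coupling of the two (Pd(PPh3)4, K2CO3, dioxane/H2O) gives (2E)-3-[2,4-bis(methoxymethoxy)phenyl]-1-{2,4-bis(methoxymethoxy)-3-[(1E)-3-methylbuta-1,3-dien-1-yl]phenyl}prop-2-en-1-one F3.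
- Dienophile: 13 is protected only at the free 4-OH (MOMCl, K2CO3, acetone) to 1-[2-hydroxy-3-iodo-4-(methoxymethoxy)phenyl]ethanone F4. Stille coupling with tributyl(3-methylbut-2-en-1-yl)stannane (Pd(PPh3)4, DMF) gives 1-[2-hydroxy-4-(methoxymethoxy)-3-(3-methylbut-2-en-1-yl)phenyl]ethanone F5. Iodine–magnesium exchange on 2 (i-PrMgCl·LiCl) and DMF give 4-(methoxymethoxy)benzaldehyde F6. Claisen–Schmidt condensation of the ketone and the aldehyde gives (2E)-1-[2-hydroxy-4-(methoxymethoxy)-3-(3-methylbut-2-en-1-yl)phenyl]-3-[4-(methoxymethoxy)phenyl]prop-2-en-1-one F7.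
- Cycloaddition: an enantioselective Diels–Alder reaction of the 2'-hydroxychalcone with the diene, promoted by a chiral boron Lewis acid from B(OPh)3 and the appropriate enantiomer of a 1,1'-bi-2-naphthol-type diol, gives after separation from the exo isomer the endo adduct [(1R,2S,6S)-2-{3-[(2E)-3-[2,4-bis(methoxymethoxy)phenyl]prop-2-enoyl]-2,6-bis(methoxymethoxy)phenyl}-6-[4-(methoxymethoxy)phenyl]-4-methylcyclohex-3-en-1-yl][2-hydroxy-4-(methoxymethoxy)-3-(3-methylbut-2-en-1-yl)phenyl]methanone F8. HCl in MeOH then gives 30.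

Second, step 3 (asymmetric annulation). The enantioselectivity and the direction of the aldol ring closure are not assured for this enone. The fallback sets out from 4 and 5 and comes back at 8.
- Annulation with NaOMe in MeOH gives racemic methyl (1R*,6S*)-6-[4-(methoxymethoxy)phenyl]-4-methyl-2-oxocyclohex-3-ene-1-carboxylate F9.
- Luche reduction gives racemic methyl (1R*,2R*,6S*)-2-hydroxy-6-[4-(methoxymethoxy)phenyl]-4-methylcyclohex-3-ene-1-carboxylate F10.
- Kinetic resolution with Burkholderia cepacia lipase and vinyl acetate acylates the (2R) carbinol (the usual lipase preference) to methyl (1R,2R,6S)-2-acetoxy-6-[4-(methoxymethoxy)phenyl]-4-methylcyclohex-3-ene-1-carboxylate F11, and leaves methyl (1S,2S,6R)-2-hydroxy-6-[4-(methoxymethoxy)phenyl]-4-methylcyclohex-3-ene-1-carboxylate F12, which is discarded.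
- The acetate is separated and cleaved by the same lipase in pH 7 buffer to give 8.

Third, step 16 (acyl–aryl coupling). The acid chloride is hindered and may lose CO at palladium or epimerise at C1 through a ketene. The fallback sets out from 25 and 21 and comes back at 29.
- The acid chloride 26, made as in the route, is treated with PhSH and pyridine at −20 °C to give S-phenyl (1R,2S,6S)-2-{3-[(2E)-3-[2,4-bis(methoxymethoxy)phenyl]prop-2-enoyl]-2,6-bis(methoxymethoxy)phenyl}-6-[4-(methoxymethoxy)phenyl]-4-methylcyclohex-3-ene-1-carbothioate F13.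
- The aryllithium 27, made from 21 as in the route, is quenched with B(OiPr)3 and hydrolysed to [2,4-bis(methoxymethoxy)-3-(3-methylbut-2-en-1-yl)phenyl]boronic acid F14.
- A base-free Liebeskind–Srogl coupling of the thioester and the boronic acid (Pd2(dba)3, P(2-furyl)3, Cu(O2CC4H3S) (copper thiophene-2-carboxylate, monovalent copper), THF, 50 °C) gives 29.

**Further compounds**

F1 | step 13 | (2E)-3-[2,4-bis(methoxymethoxy)phenyl]-1-[3-iodo-2,4-bis(methoxymethoxy)phenyl]prop-2-en-1-one | COCOc1ccc(/C=C/C(=O)c2ccc(OCOC)c(I)c2OCOC)c(OCOC)c1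
F2 | step 13 | 4,4,5,5-tetramethyl-2-[(1E)-3-methylbuta-1,3-dien-1-yl]-1,3,2-dioxaborolane | CC(=C)/C=C/B1OC(C)(C)C(C)(C)O1
F3 | step 13 | (2E)-3-[2,4-bis(methoxymethoxy)phenyl]-1-{2,4-bis(methoxymethoxy)-3-[(1E)-3-methylbuta-1,3-dien-1-yl]phenyl}prop-2-en-1-one | COCOc1ccc(/C=C/C(=O)c2ccc(OCOC)c(/C=C/C(C)=C)c2OCOC)c(OCOC)c1
F4 | step 13 | 1-[2-hydroxy-3-iodo-4-(methoxymethoxy)phenyl]ethanone | CC(=O)c1ccc(OCOC)c(I)c1O
F5 | step 13 | 1-[2-hydroxy-4-(methoxymethoxy)-3-(3-methylbut-2-en-1-yl)phenyl]ethanone | CC(=O)c1ccc(OCOC)c(CC=C(C)C)c1O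
F6 | step 13 | 4-(methoxymethoxy)benzaldehyde | COCOc1ccc(C=O)cc1
F7 | step 13 | (2E)-1-[2-hydroxy-4-(methoxymethoxy)-3-(3-methylbut-2-en-1-yl)phenyl]-3-[4-(methoxymethoxy)phenyl]prop-2-en-1-one | COCOc1ccc(/C=C/C(=O)c2ccc(OCOC)c(CC=C(C)C)c2O)cc1
F8 | step 13 | [(1R,2S,6S)-2-{3-[(2E)-3-[2,4-bis(methoxymethoxy)phenyl]prop-2-enoyl]-2,6-bis(methoxymethoxy)phenyl}-6-[4-(methoxymethoxy)phenyl]-4-methylcyclohex-3-en-1-yl][2-hydroxy-4-(methoxymethoxy)-3-(3-methylbut-2-en-1-yl)phenyl]methanone | CC(C)=CCc1c(OCOC)ccc(C(=O)[C@H]2[C@@H](c3c(OCOC)ccc(C(=O)/C=C/c4ccc(OCOC)cc4OCOC)c3OCOC)C=C(C)C[C@@H]2c2ccc(OCOC)cc2)c1O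
F9 | step 3 | racemic methyl (1R*,6S*)-6-[4-(methoxymethoxy)phenyl]-4-methyl-2-oxocyclohex-3-ene-1-carboxylate (both enantiomers) | COC(=O)[C@H]1C(=O)C=C(C)C[C@@H]1c1ccc(OCOC)cc1.COC(=O)[C@@H]1C(=O)C=C(C)C[C@H]1c1ccc(OCOC)cc1
F10 | step 3 | racemic methyl (1R*,2R*,6S*)-2-hydroxy-6-[4-(methoxymethoxy)phenyl]-4-methylcyclohex-3-ene-1-carboxylate (both enantiomers) | COC(=O)[C@H]1[C@H](O)C=C(C)C[C@@H]1c1ccc(OCOC)cc1.COC(=O)[C@@H]1[C@@H](O)C=C(C)C[C@H]1c1ccc(OCOC)cc1
F11 | step 3 | methyl (1R,2R,6S)-2-acetoxy-6-[4-(methoxymethoxy)phenyl]-4-methylcyclohex-3-ene-1-carboxylate | COC(=O)[C@H]1[C@H](OC(C)=O)C=C(C)C[C@@H]1c1ccc(OCOC)cc1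
F12 | step 3 | methyl (1S,2S,6R)-2-hydroxy-6-[4-(methoxymethoxy)phenyl]-4-methylcyclohex-3-ene-1-carboxylate | COC(=O)[C@@H]1[C@@H](O)C=C(C)C[C@H]1c1ccc(OCOC)cc1
F13 | step 16 | S-phenyl (1R,2S,6S)-2-{3-[(2E)-3-[2,4-bis(methoxymethoxy)phenyl]prop-2-enoyl]-2,6-bis(methoxymethoxy)phenyl}-6-[4-(methoxymethoxy)phenyl]-4-methylcyclohex-3-ene-1-carbothioate | O=C(Sc1ccccc1)[C@H]1[C@@H](c2c(OCOC)ccc(C(=O)/C=C/c3ccc(OCOC)cc3OCOC)c2OCOC)C=C(C)C[C@@H]1c1ccc(OCOC)cc1
F14 | step 16 | [2,4-bis(methoxymethoxy)-3-(3-methylbut-2-en-1-yl)phenyl]boronic acid | OB(O)c1ccc(OCOC)c(CC=C(C)C)c1OCOC
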